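The constants are hidden, so you start from what the readings say about them.

| setting | green | red | flask |
|---|---|---|---|
| substrate | 0.14 M | 0.22 M | 0.29 M |
| coupling partner | 0.58 M (fed, over 4.0 min) | 0.58 M (fed, over 4.0 min) | 0.580 M (fed, over 4.0 min) |
| remark | run made earlier; the fed solution adds 0.20 times the starting volume | run made earlier; the fed solution adds 0.20 times the starting volume | the fed solution adds 0.20 times the starting volume |
| time |  |  | 4.0 min |

| run | time / min | substrate / % | target / % |
|---|---|---|---|
| green | 0.333 | 99.5 | 0.7 |
| green | 0.667 | 97.1 | 3.8 |
| green | 1.00 | 94.2 | 5.3 |
| green | 1.33 | 90.2 | 9.8 |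
| green | 1.50 | 88.1 | 12.6 |
| green | 2.00 | 78.3 | 19.1 |
| green | 2.50 | 69.1 | 25.4 |
| red | 0.200 | 98.6 | 0.4 |
| red | 0.333 | 99.4 | 1.9 |
| red | 0.417 | 98.4 | 1.1 |
| red | 0.667 | 97.0 | 2.4 |
| red | 1.00 | 94.1 | 5.1 |
| red | 1.50 | 87.8 | 12.4 |
| red | 2.50 | 71.7 | 24.9 |

(each reading ± 0.5 percentage points)

- amounts and yields of by-product count idle adduct too
- charges are per starting volume, the dose included; the dosed solution carries all of it
- the analysis behind the earlier runs scatters by 0.5 percentage points, standard deviation
- candidate steps: substrate + coupling partner <-> target + by-product; coupling partner + by-product <-> idle adduct; target -> over-reaction product A; coupling partner + target -> over-reaction product B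
- the earlier runs do not show how much of coupling partner is bound; that part of a forecast is a guess

Let s be the fraction of the substrate charge left. Green and red differ in substrate, yet at 2.50 min the fraction s is 69.1% in green and 71.7% in red. So the step looks pseudo-first-order in substrate.

Freeze that. Call ln(1/s) the exposure. If coupling partner builds up in step with time, exposure grows with time squared and with the charge of coupling partner.

But red lags green by 2.6 percentage points, beyond the scatter of 0.5 points. Scaled to the end of the dose and divided by the charge, green gives 1.63 M⁻¹ and red 1.47 M⁻¹. So read the gap as a cost of substrate, and extend the line to the flask's 0.29 M: 1.33 M⁻¹. This end-of-dose exposure per molar of coupling partner charged is what you carry.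

1. part of the substrate that has reacted at 4.0 min
2. share of the unused coupling partner that is free and not bound as idle adduct, at 4.0 min

For the flask it gives 53.6% reacted. The readings do not show how much coupling partner is bound, so you set no free share of your own.

The forecast says 49% reacted, below your conversion, and 80% free, and of the second number it says: “The free share is largely a guess”.

The flask gives 49.5% reacted and 94.2% free.

    substrate + coupling partner ⇌ target + by-product (K = 2.10, k = 0.0160 M⁻¹ s⁻¹)
    coupling partner + by-product ⇌ idle adduct, settled at all times (K = 0.610 M⁻¹)
    target → over-reaction product A (k = 2.70 × 10⁻⁶ s⁻¹)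
    coupling partner + target → over-reaction product B (k = 0.0140 M⁻¹ s⁻¹)

At 4.00 min the flask holds 0.0190 M of idle adduct. Its exposure is 0.683, which is 0.888 of what your coefficient gave. Keep that factor and put the neighbour's 0.99 M of coupling partner into the coefficient: you get 68.8% reacted. That neighbour flask gives 68.4%.

Readings and results stem from a simulated flask with constants of no real substance; noise was put on by code.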